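**Retrosynthetic overview**
1. Endgame: the (S)-lactol is released last by neutral hydrogenolysis of a 1-phenylethyl acetal together with the phenol benzyl ether. That acetal is obtained as one diastereomer by acid-mediated epimer equilibration coupled to crystallisation, after aqueous acid has unmasked the ring A aldehyde and the lactol.
2. Key disconnection: the seven-membered depsidone lactone is opened at the ring A aryl–C(=O) bond and the ring B aryl–O(ester) bond, which removes CO2 and leaves a diaryl ether with C–I on ring A and C–F on ring B.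
3. Enabling feature: in ring B the carbon that carries the ester oxygen is para to the carbon bearing the phthalide C=O, and the fused five-membered lactone holds that C=O coplanar with ring B, so this carbon is an SNAr site as C–F. In ring A the carbon that receives the carboxyl is para to OMe (selective iodination) and ortho to the ether oxygen, which sets up a seven-membered closure.
4. Diaryl ether: SNAr of the ring A ortho-formyl phenol at the ring B fluoride ortho to CHO. Phthalide: acid lactonisation of the ortho-formyl benzamide.
5. Ring order: both benzene rings are bought; the five-membered phthalide lactone (step 8) is formed before the seven-membered dioxepinone (step 10).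

Key step: step 10

Assumptions: the lactol carbon is a hemiacetal that can epimerise by ring–chain tautomerism with the 2-formylbenzoic acid form, so it is fixed as a stable acetal (step 12), liberated only in the last step under neutral aprotic conditions, and the product is to be kept as a solid or in neutral aprotic solution; the 1-phenylethanol of step 12 is defined as the enantiomer that makes the (1S) acetal the less soluble of the two epimers.

**Route**

Step 1
Reactants: 1 1-fluoro-3-methoxy-5-methylbenzene
Product: 3 2-fluoro-6-methoxy-4-methylbenzaldehyde, via aryllithium 2 (not isolated)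
Conditions: n-BuLi, THF, −78 °C; DMF, −78 → 0 °C; aq. HCl
Reagents that add atoms: N,N-dimethylformamide CN(C)C=O
Why: Directed ortho-lithiation should take the proton between F and OMe, the most acidic one, and DMF formylates the aryllithium (Bouveault-type formylation).

Step 2
Reactants: 3 2-fluoro-6-methoxy-4-methylbenzaldehyde
Product: 4 2-fluoro-3-iodo-6-methoxy-4-methylbenzaldehyde
Conditions: NIS, TFA, MeCN, rt → 50 °C
Reagents that add atoms: N-iodosuccinimide O=C1CCC(=O)N1I
Why: Electrophilic aromatic iodination should go para to OMe, at the position flanked by the small F and by CH3 and meta to CHO, which is both the most activated and the less hindered site.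

Step 3
Reactants: 4 2-fluoro-3-iodo-6-methoxy-4-methylbenzaldehyde
Product: 5 2-hydroxy-3-iodo-6-methoxy-4-methylbenzaldehyde
Conditions: KOH, DMSO/H2O, 60 °C; then 1 M HCl
Reagents that add atoms: potassium hydroxide [K+].[OH-]
Why: SNAr by hydroxide at the fluoride ortho to the formyl group (Meisenheimer anion delocalised into CHO) should give the salicylaldehyde, and the iodide is not an SNAr leaving group under these conditions.

Step 4
Reactants: 6 4,5-difluoro-2-hydroxybenzoic acid
Product: 8 N,N-diethyl-4,5-difluoro-2-hydroxybenzamide, via acid chloride 7 (not isolated)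
Conditions: SOCl2, cat. DMF, toluene, 70 °C; then Et2NH (excess), CH2Cl2, 0 °C
Reagents that add atoms: diethylamine CCNCC
Why: Acid chloride formation followed by N-acylation of the amine, which at 0 °C is far faster than SNAr at either C–F.

Step 5
Reactants: 8 N,N-diethyl-4,5-difluoro-2-hydroxybenzamide
Product: 9 2-(benzyloxy)-N,N-diethyl-4,5-difluorobenzamide
Conditions: BnBr, K2CO3, DMF, rt
Reagents that add atoms: benzyl bromide BrCc1ccccc1
Why: Williamson etherification of the phenoxide with a reactive benzylic halide; at room temperature the phenoxide should not displace the ring fluorides.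

Step 6
Reactants: 9 2-(benzyloxy)-N,N-diethyl-4,5-difluorobenzamide
Product: 11 6-(benzyloxy)-N,N-diethyl-3,4-difluoro-2-formylbenzamide, via arylmagnesium chloride 10 (not isolated)
Conditions: TMPMgCl·LiCl, THF, 0 °C; DMF, 0 °C → rt; aq. HCl
Reagents that add atoms: N,N-dimethylformamide CN(C)C=O
Why: Directed ortho-magnesiation should occur at the C–H flanked by the coordinating amide and by F, and DMF formylates the arylmagnesium; the magnesium amide base avoids aryne formation by fluoride loss and deprotonation of the benzyl ether.

Step 7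
Reactants: 5 2-hydroxy-3-iodo-6-methoxy-4-methylbenzaldehyde; 11 6-(benzyloxy)-N,N-diethyl-3,4-difluoro-2-formylbenzamide
Product: 12 6-(benzyloxy)-N,N-diethyl-4-fluoro-2-formyl-3-(2-formyl-6-iodo-3-methoxy-5-methylphenoxy)benzamide
Conditions: Cs2CO3, DMSO, 70 °C
Reagents that add atoms: none
Why: SNAr diaryl ether formation, in which the phenoxide should attack the fluoride ortho to CHO, whereas the other fluoride is para only to an amide twisted out of plane by its two ortho neighbours and should stay.

Step 8
Reactants: 12 6-(benzyloxy)-N,N-diethyl-4-fluoro-2-formyl-3-(2-formyl-6-iodo-3-methoxy-5-methylphenoxy)benzamide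
Product: 13 racemic 2-{[7-(benzyloxy)-5-fluoro-3-hydroxy-1-oxo-1,3-dihydro-2-benzofuran-4-yl]oxy}-3-iodo-6-methoxy-4-methylbenzaldehyde
Conditions: 3 M HCl, 1,4-dioxane, 80 °C
Reagents that add atoms: water O
Why: Acid hydrolysis with neighbouring-group assistance, in which the hydrate of the ortho-formyl group attacks the protonated amide (5-exo) and expels diethylamine to give the 3-hydroxyphthalide; the lactol centre forms racemic and is labile at this stage.

Step 9
Reactants: 13 racemic hydroxyphthalide diaryl ether
Product: 14 racemic 7-(benzyloxy)-4-[2-(dimethoxymethyl)-6-iodo-3-methoxy-5-methylphenoxy]-5-fluoro-3-methoxy-2-benzofuran-1(3H)-one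
Conditions: HC(OMe)3, MeOH, CSA (cat.), 50 °C; Et3N quench
Reagents that add atoms: trimethyl orthoformate COC(OC)OC; methanol CO
Why: Acid-catalysed acetalisation should convert the ring A aldehyde into its dimethyl acetal and the lactol into the pseudo-ester (3-methoxyphthalide), which masks both against the Grignard reagent and locks the ring B carbonyl as a planar lactone para to C–F.

Step 10
Reactants: 14 racemic iodo fluoro diaryl ether (dimethyl acetal, 3-methoxyphthalide)
Product: 18 racemic 4-(benzyloxy)-11-(dimethoxymethyl)-1,10-dimethoxy-8-methyl-1H-isobenzofuro[4,5-b][1,4]benzodioxepine-3,7-dione, via arylmagnesium chloride 15 (not isolated), via chloromagnesium carboxylate 16 (not isolated), via caesium carboxylate 17 (not isolated)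
Conditions: i-PrMgCl·LiCl, THF, −40 °C; CO2 (1 atm), −40 °C → rt; volatiles (THF, 2-iodopropane) removed in vacuo; Cs2CO3 (1.1 equiv), DMSO, 90 °C (one pot)
Reagents that add atoms: carbon dioxide O=C=O
Why: Proposed new method: iodine–magnesium exchange gives the ring A arylmagnesium 15, which adds to CO2 to form the aryl–carboxyl C–C bond; after Mg-to-Cs exchange the carboxylate oxygen attacks the ring B C–F carbon by addition–elimination (Meisenheimer complex, loss of fluoride) to form the aryl–O ester bond, so CO2 becomes the O–C(=O) bridge of the depsidone. The closest known reactions are Grignard carboxylation and intramolecular SNAr O-arylation (carboxylate displacement of activated aryl fluorides to aryl esters, phenoxide SNAr closures of dibenzo-fused seven-membered rings); closing a depsidone lactone by carboxylate SNAr in tandem with CO2 capture is the untested part. The seven-membered dioxepinone ring closes by intramolecular SNAr (7-exo attack on the sp2 C–F carbon), the ether oxygen already holding carboxylate and C–F in a 1,6-relationship. No stereocentre is formed, and the racemic acetal carbon of the pseudo-ester is not touched. The step needs chemoselective exchange at C–I over addition to the lactone, which the low temperature and a carbonyl that cannot be reached intramolecularly should secure, and an activated site for the weak carboxylate nucleophile, which the substrate supplies as the single fluoride para to the coplanar phthalide carbonyl; 2-iodopropane is removed before heating so that it cannot alkylate the carboxylate.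

Step 11
Reactants: 18 racemic protected depsidone
Product: 19 racemic 4-(benzyloxy)-1-hydroxy-10-methoxy-8-methyl-3,7-dioxo-1,3-dihydro-7H-isobenzofuro[4,5-b][1,4]benzodioxepine-11-carbaldehyde
Conditions: 2 M HCl, THF, 50 °C
Reagents that add atoms: water O
Why: Acid-catalysed acetal hydrolysis should free the ring A aldehyde and convert the 3-methoxyphthalide into the 3-hydroxyphthalide, while the aryl ester of the depsidone and the benzyl ether are stable to dilute aqueous acid.

Step 12
Reactants: 19 racemic lactol benzyl ether
Product: 21 (1S)-4-(benzyloxy)-10-methoxy-8-methyl-3,7-dioxo-1-(1-phenylethoxy)-1,3-dihydro-7H-isobenzofuro[4,5-b][1,4]benzodioxepine-11-carbaldehyde, via (1R) acetal epimer 20 (not isolated)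
Conditions: enantiopure 1-phenylethanol (1.5 equiv) of the appropriate hand, PPTS (cat.), 4 Å MS, toluene, 60 °C; then heptane, slurry aged 40 °C → rt with the acid still present; filtration
Reagents that add atoms: 1-phenylethanol CC(O)c1ccccc1
Why: Acid-catalysed pseudo-ester (acetal) formation through the acyloxocarbenium ion gives both epimers, which keep interconverting through that ion in solution while the less soluble one crystallises (crystallisation-induced diastereomer transformation, the reaction type known for 5-alkoxy-2(5H)-furanones of chiral alcohols), so the (1R) epimer 20 should be drained into the (1S) acetal 21; the acetal configuration is thus set by the hand of the auxiliary through the crystal lattice, and since the alcohol C–O bond is not broken the auxiliary keeps its configuration.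

Step 13
Reactants: 21 1-phenylethyl (1S) acetal benzyl ether
Product: 22 (1S)-1,4-dihydroxy-10-methoxy-8-methyl-3,7-dioxo-1,3-dihydro-7H-isobenzofuro[4,5-b][1,4]benzodioxepine-11-carbaldehyde (target)
Conditions: H2 (1 atm), 10% Pd/C, EtOAc, rt; filtration and evaporation below 25 °C
Reagents that add atoms: none
Why: Hydrogenolysis should cleave the two exocyclic benzylic C–O bonds (PhCH2–OAr and PhCH(CH3)–O) but not the bonds at the acetal carbon, so the (S) configuration fixed in 21 is carried into the lactol; the in-plane phthalide C–O bond resists hydrogenolysis and the hindered ring A aldehyde should be reduced much more slowly than the benzyl groups are removed.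

**Compound list**
1 | 1-fluoro-3-methoxy-5-methylbenzene | COc1cc(C)cc(F)c1 | starting material
2 | (2-fluoro-6-methoxy-4-methylphenyl)lithium | [Li]c1c(F)cc(C)cc1OC | intermediate
3 | 2-fluoro-6-methoxy-4-methylbenzaldehyde | COc1cc(C)cc(F)c1C=O | intermediate
4 | 2-fluoro-3-iodo-6-methoxy-4-methylbenzaldehyde | COc1cc(C)c(I)c(F)c1C=O | intermediate
5 | 2-hydroxy-3-iodo-6-methoxy-4-methylbenzaldehyde | COc1cc(C)c(I)c(O)c1C=O | intermediate
6 | 4,5-difluoro-2-hydroxybenzoic acid | OC(=O)c1cc(F)c(F)cc1O | starting material
7 | 4,5-difluoro-2-hydroxybenzoyl chloride | O=C(Cl)c1cc(F)c(F)cc1O | intermediate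
8 | N,N-diethyl-4,5-difluoro-2-hydroxybenzamide | CCN(CC)C(=O)c1cc(F)c(F)cc1O | intermediate
9 | 2-(benzyloxy)-N,N-diethyl-4,5-difluorobenzamide | CCN(CC)C(=O)c1cc(F)c(F)cc1OCc1ccccc1 | intermediate
10 | [3-(benzyloxy)-2-(diethylcarbamoyl)-5,6-difluorophenyl]magnesium chloride | CCN(CC)C(=O)c1c([Mg]Cl)c(F)c(F)cc1OCc1ccccc1 | intermediate
11 | 6-(benzyloxy)-N,N-diethyl-3,4-difluoro-2-formylbenzamide | CCN(CC)C(=O)c1c(C=O)c(F)c(F)cc1OCc1ccccc1 | intermediate
12 | 6-(benzyloxy)-N,N-diethyl-4-fluoro-2-formyl-3-(2-formyl-6-iodo-3-methoxy-5-methylphenoxy)benzamide | COc1cc(C)c(I)c(Oc2c(F)cc(OCc3ccccc3)c(C(=O)N(CC)CC)c2C=O)c1C=O | intermediate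
13 | racemic 2-{[7-(benzyloxy)-5-fluoro-3-hydroxy-1-oxo-1,3-dihydro-2-benzofuran-4-yl]oxy}-3-iodo-6-methoxy-4-methylbenzaldehyde | COc1cc(C)c(I)c(Oc2c(F)cc(OCc3ccccc3)c3C(=O)OC(O)c23)c1C=O | intermediate
14 | racemic 7-(benzyloxy)-4-[2-(dimethoxymethyl)-6-iodo-3-methoxy-5-methylphenoxy]-5-fluoro-3-methoxy-2-benzofuran-1(3H)-one | COc1cc(C)c(I)c(Oc2c(F)cc(OCc3ccccc3)c3C(=O)OC(OC)c23)c1C(OC)OC | intermediate
15 | arylmagnesium chloride from 14 (MgCl in place of I on ring A) | COc1cc(C)c([Mg]Cl)c(Oc2c(F)cc(OCc3ccccc3)c3C(=O)OC(OC)c23)c1C(OC)OC | intermediate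
16 | chloromagnesium carboxylate (CO2MgCl in place of I on ring A) | COc1cc(C)c(C(=O)O[Mg]Cl)c(Oc2c(F)cc(OCc3ccccc3)c3C(=O)OC(OC)c23)c1C(OC)OC | intermediate
17 | caesium carboxylate (same anion, Cs counter-ion) | COc1cc(C)c(C(=O)[O-])c(Oc2c(F)cc(OCc3ccccc3)c3C(=O)OC(OC)c23)c1C(OC)OC.[Cs+] | intermediate
18 | racemic protected depsidone: 4-(benzyloxy)-11-(dimethoxymethyl)-1,10-dimethoxy-8-methyl-1H-isobenzofuro[4,5-b][1,4]benzodioxepine-3,7-dione | COc1cc(C)c2c(c1C(OC)OC)Oc1c(cc(OCc3ccccc3)c3c1C(OC)OC3=O)OC2=O | intermediate
19 | racemic 4-(benzyloxy)-1-hydroxy-10-methoxy-8-methyl-3,7-dioxo-1,3-dihydro-7H-isobenzofuro[4,5-b][1,4]benzodioxepine-11-carbaldehyde | COc1cc(C)c2c(c1C=O)Oc1c(cc(OCc3ccccc3)c3c1C(O)OC3=O)OC2=O | intermediate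
20 | (1R)-4-(benzyloxy)-10-methoxy-8-methyl-3,7-dioxo-1-(1-phenylethoxy)-1,3-dihydro-7H-isobenzofuro[4,5-b][1,4]benzodioxepine-11-carbaldehyde (epimer of 21 at the acetal carbon; stays in solution and equilibrates to 21; the SMILES of 20, 21 and 1-phenylethanol omit the configuration of the enantiopure auxiliary) | COc1cc(C)c2c(c1C=O)Oc1c(cc(OCc3ccccc3)c3c1[C@H](OC(C)c1ccccc1)OC3=O)OC2=O | intermediate
21 | (1S)-4-(benzyloxy)-10-methoxy-8-methyl-3,7-dioxo-1-(1-phenylethoxy)-1,3-dihydro-7H-isobenzofuro[4,5-b][1,4]benzodioxepine-11-carbaldehyde | COc1cc(C)c2c(c1C=O)Oc1c(cc(OCc3ccccc3)c3c1[C@@H](OC(C)c1ccccc1)OC3=O)OC2=O | intermediate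
22 | (1S)-1,4-dihydroxy-10-methoxy-8-methyl-3,7-dioxo-1,3-dihydro-7H-isobenzofuro[4,5-b][1,4]benzodioxepine-11-carbaldehyde | COc1cc(C)c2c(c1C=O)Oc1c(cc(O)c3c1[C@@H](O)OC3=O)OC2=O | target

**Step count and risks**

Total: 13 steps. Longest linear sequence: 10 steps (steps 1–3 or 4–6, then 7–13).

Steps most likely to fail:

1. Step 10 (proposed new method). The carboxylate is a weak nucleophile and the ring is activated by one carbonyl only, so the displacement of fluoride may be too slow and the sequence may stop at the open carboxylate; the Grignard reagent may also add to the lactone during the exchange. Fallback with known chemistry, from 14: the fluoride is first replaced by hydroxyl with a strong oxygen nucleophile (acetohydroxamic acid, K2CO3, DMSO, 80 °C) to give the phenol F1. F1 is treated with two equivalents of i-PrMgCl·LiCl (the first deprotonates the phenol), then CO2, and worked up at pH 5 to give the hydroxy acid F2. F2 is closed by the classical depsidone lactonisation (DCC, cat. DMAP, CH2Cl2) and comes back to the route at 18.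

2. Step 12. The crystallisation may deposit no solid at all, or the epimers may interconvert too slowly under the mild acid, so that the equilibration does not converge on one diastereomer. Fallback, from 19, which separates enantiomers on a chiral phase instead of crystallising a diastereomer: acetalisation with benzyl alcohol (PPTS, 4 Å MS, toluene, 60 °C) gives the racemic benzyl pseudo-ester F3. Preparative SFC on a chiral stationary phase gives the (1S) enantiomer F4, while the (1R) enantiomer F5 is racemised under the acetalisation conditions and resolved again. Hydrogenolysis of F4 (H2, Pd/C, EtOAc, rt) removes both primary benzyl groups and comes back to the route at 22.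

3. Step 13. The ring A formyl group may be reduced while the slower secondary benzylic C–O bond is being cleaved, or the freed lactol may epimerise on the catalyst by ring–chain tautomerism. Fallback, from 19: the benzyl ether is removed without hydrogen (BCl3, pentamethylbenzene, CH2Cl2, −78 °C, at which the methyl ether should stay) to give the racemic lactol phenol F6. Acetalisation with (S)-1-(naphthalen-2-yl)ethanol (PPTS, 4 Å MS, toluene) and separation gives the (1S) acetal F7, while its (1R) epimer F8 is re-equilibrated. Oxidative removal of the naphthylethyl group from F7 (DDQ, CH2Cl2/pH 7 buffer, 0 °C) cleaves only the auxiliary C–O bond and should come back to the route at 22.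

**Further compounds**
F1 | step 10 | racemic 7-(benzyloxy)-4-[2-(dimethoxymethyl)-6-iodo-3-methoxy-5-methylphenoxy]-5-hydroxy-3-methoxy-2-benzofuran-1(3H)-one | COc1cc(C)c(I)c(Oc2c(O)cc(OCc3ccccc3)c3C(=O)OC(OC)c23)c1C(OC)OC
F2 | step 10 | racemic 2-{[7-(benzyloxy)-5-hydroxy-3-methoxy-1-oxo-1,3-dihydro-2-benzofuran-4-yl]oxy}-3-(dimethoxymethyl)-4-methoxy-6-methylbenzoic acid | COc1cc(C)c(C(=O)O)c(Oc2c(O)cc(OCc3ccccc3)c3C(=O)OC(OC)c23)c1C(OC)OC
F3 | step 12 | racemic 1,4-bis(benzyloxy)-10-methoxy-8-methyl-3,7-dioxo-1,3-dihydro-7H-isobenzofuro[4,5-b][1,4]benzodioxepine-11-carbaldehyde | COc1cc(C)c2c(c1C=O)Oc1c(cc(OCc3ccccc3)c3c1C(OCc1ccccc1)OC3=O)OC2=O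
F4 | step 12 | (1S)-1,4-bis(benzyloxy)-10-methoxy-8-methyl-3,7-dioxo-1,3-dihydro-7H-isobenzofuro[4,5-b][1,4]benzodioxepine-11-carbaldehyde | COc1cc(C)c2c(c1C=O)Oc1c(cc(OCc3ccccc3)c3c1[C@@H](OCc1ccccc1)OC3=O)OC2=O
F5 | step 12 | (1R)-1,4-bis(benzyloxy)-10-methoxy-8-methyl-3,7-dioxo-1,3-dihydro-7H-isobenzofuro[4,5-b][1,4]benzodioxepine-11-carbaldehyde | COc1cc(C)c2c(c1C=O)Oc1c(cc(OCc3ccccc3)c3c1[C@H](OCc1ccccc1)OC3=O)OC2=O
F6 | step 13 | racemic 1,4-dihydroxy-10-methoxy-8-methyl-3,7-dioxo-1,3-dihydro-7H-isobenzofuro[4,5-b][1,4]benzodioxepine-11-carbaldehyde | COc1cc(C)c2c(c1C=O)Oc1c(cc(O)c3c1C(O)OC3=O)OC2=O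
F7 | step 13 | (1S)-4-hydroxy-10-methoxy-8-methyl-1-[(1S)-1-(naphthalen-2-yl)ethoxy]-3,7-dioxo-1,3-dihydro-7H-isobenzofuro[4,5-b][1,4]benzodioxepine-11-carbaldehyde | COc1cc(C)c2c(c1C=O)Oc1c(cc(O)c3c1[C@@H](O[C@@H](C)c1ccc4ccccc4c1)OC3=O)OC2=O
F8 | step 13 | (1R)-4-hydroxy-10-methoxy-8-methyl-1-[(1S)-1-(naphthalen-2-yl)ethoxy]-3,7-dioxo-1,3-dihydro-7H-isobenzofuro[4,5-b][1,4]benzodioxepine-11-carbaldehyde | COc1cc(C)c2c(c1C=O)Oc1c(cc(O)c3c1[C@H](O[C@@H](C)c1ccc4ccccc4c1)OC3=O)OC2=O
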